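Numbering: cyclopentene C1–C5 (C4 methyl), seven-membered ring C1, C5–C10, side chain C11–C15. The route rests on the C7–C8 disconnection of the seven-membered ring. Because O6 and C12 are 1,4-related through C7 and C11, they are tied as an α-methylbutenolide (temporary ring) on a trans-disubstituted cyclopentene; C7 becomes an enoate β-carbon, and C8, next to the C9 carbinol, is a primary iodide from D-glyceraldehyde. One 7-exo-trig radical conjugate cyclization forms C7–C8, closes the seven-membered ring cis-fused to the lactone (C7) and sets C11 by convex-face hydrogen delivery. Acetylide opening of the lactone then frees 6-OH and builds the side chain.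

Key step: step 10

Remarks before the steps:
- Full numbering used in all names: ring fusion C1/C5; cyclopentene C1–C2–C3=C4(CH3)–C5; seven-membered ring C5–C6(O)–C7–C8–C9(O)–C10(=C18H2)–C1; side chain C7–C11(CH3)–C12(O)–C13=C14–C15(CH3)2(O). The target is (1R,5S,6R,7S,9R,11R,12S,13E), with a trans C1/C5 ring fusion.
- L in step 3 is the phosphoramidite O,O'-(1,1'-binaphthyl-2,2'-diyl) N,N-bis(1-phenylethyl)phosphoramidite. Assumption: the ligand enantiomer that gives the 3R product is identified in a first run; because C9 is already fixed, the other C1 epimer is a diastereomer and is removed by chromatography.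
- Compounds 1, 4, 5, 13 and 19 and all reagents are taken as commercially available.

Step 1
Reactants: 1 (R)-2,2-dimethyl-1,3-dioxolane-4-carbaldehyde
Product: 2 (S)-4-ethynyl-2,2-dimethyl-1,3-dioxolane
Conditions: Ohira–Bestmann reagent, K2CO3, MeOH, 0 °C → rt
Reagents that add atoms: dimethyl (1-diazo-2-oxopropyl)phosphonate, COP(=O)(OC)C(=[N+]=[N-])C(C)=O
Why: Seyferth–Gilbert homologation in the Ohira–Bestmann variant should turn the aldehyde into the terminal alkyne under mild base, carrying the dioxolane stereocentre (the future C9) through unchanged.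

Step 2
Reactants: 2 (S)-4-ethynyl-2,2-dimethyl-1,3-dioxolane
Product: 3 tributyl{1-[(4R)-2,2-dimethyl-1,3-dioxolan-4-yl]ethenyl}stannane
Conditions: Bu3SnH, Mo(CO)3(CNtBu)3 (2 mol%), hydroquinone, THF, 55 °C
Reagents that add atoms: tributylstannane, CCCC[SnH](CCCC)CCCC
Why: Molybdenum-catalysed hydrostannation of a terminal alkyne with a propargylic oxygen is α-selective (syn addition, tin on the internal carbon), so it should give the 1,1-disubstituted alkenylstannane that becomes C10 with C18, without creating a stereocentre.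

Step 3
Reactants: 3 tributyl{1-[(4R)-2,2-dimethyl-1,3-dioxolan-4-yl]ethenyl}stannane; 4 cyclopent-2-en-1-one; 5 prop-2-enal (acrolein)
Product: 9 (2R,3R)-3-{1-[(4S)-2,2-dimethyl-1,3-dioxolan-4-yl]ethenyl}-2-[(1R)-1-hydroxyprop-2-en-1-yl]cyclopentan-1-one, via alkenyllithium 6 (not isolated), via alkenyldimethylalane 7 (not isolated), via aluminium enolate 8 (not isolated)
Conditions: nBuLi, THF, −78 °C; Me2AlCl; Cu(OTf)2 (5 mol%), L (10 mol%), 4, Et2O, −30 °C; 5, −78 °C; aq. Rochelle salt
Reagents that add atoms: none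
Why: Tin–lithium exchange and transmetalation give alkenylalane 7, whose copper-catalysed asymmetric conjugate addition to 4 should set C1 under ligand control and leave the aluminium (E)-enolate 8, and the aldol addition of 8 to acrolein should occur anti to the C1 substituent (trans C1/C5) through a Zimmerman–Traxler chair (anti C5/C6, that is 6R).

Step 4
Reactants: 9 (2R,3R)-3-{1-[(4S)-2,2-dimethyl-1,3-dioxolan-4-yl]ethenyl}-2-[(1R)-1-hydroxyprop-2-en-1-yl]cyclopentan-1-one
Product: 10 N'-[(1E,2S,3R)-3-{1-[(4S)-2,2-dimethyl-1,3-dioxolan-4-yl]ethenyl}-2-[(1R)-1-hydroxyprop-2-en-1-yl]cyclopentylidene]-2,4,6-tri(propan-2-yl)benzenesulfonohydrazide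
Conditions: 2,4,6-iPr3C6H2SO2NHNH2, THF, rt
Reagents that add atoms: 2,4,6-tri(propan-2-yl)benzenesulfonohydrazide, CC(C)c1cc(C(C)C)c(S(=O)(=O)NN)c(C(C)C)c1
Why: Condensation of the ketone with the bulky arenesulfonyl hydrazide should give the hydrazone with the N–N bond on the side of the unsubstituted C3, under neutral conditions that spare the β-hydroxy ketone and the acetonide and leave C5 in its trans configuration.

Step 5
Reactants: 10 N'-[(1E,2S,3R)-3-{1-[(4S)-2,2-dimethyl-1,3-dioxolan-4-yl]ethenyl}-2-[(1R)-1-hydroxyprop-2-en-1-yl]cyclopentylidene]-2,4,6-tri(propan-2-yl)benzenesulfonohydrazide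
Product: 12 (1R)-1-[(1S,5R)-5-{1-[(4S)-2,2-dimethyl-1,3-dioxolan-4-yl]ethenyl}-2-methylcyclopent-2-en-1-yl]prop-2-en-1-ol, via alkenyllithium 11 (not isolated)
Conditions: nBuLi (3.3 equiv), THF, −78 → 0 °C; MeI, −78 °C → rt
Reagents that add atoms: iodomethane, CI
Why: Shapiro reaction: after N–H and O–H are deprotonated, the third equivalent of base should remove a C3 proton syn to the N-anion, loss of sulfinate and N2 gives C4 alkenyllithium 11 regiospecifically, and MeI methylates it to the C3=C4 alkene without touching a stereocentre.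

Step 6
Reactants: 12 (1R)-1-[(1S,5R)-5-{1-[(4S)-2,2-dimethyl-1,3-dioxolan-4-yl]ethenyl}-2-methylcyclopent-2-en-1-yl]prop-2-en-1-ol; 13 2-methylprop-2-enoyl chloride
Product: 14 (1R)-1-[(1S,5R)-5-{1-[(4S)-2,2-dimethyl-1,3-dioxolan-4-yl]ethenyl}-2-methylcyclopent-2-en-1-yl]prop-2-en-1-yl 2-methylprop-2-enoate
Conditions: Et3N, DMAP (cat.), CH2Cl2, 0 °C
Reagents that add atoms: none
Why: DMAP-catalysed O-acylation of the secondary allylic alcohol, with retention at C6.

Step 7
Reactants: 14 (1R)-1-[(1S,5R)-5-{1-[(4S)-2,2-dimethyl-1,3-dioxolan-4-yl]ethenyl}-2-methylcyclopent-2-en-1-yl]prop-2-en-1-yl 2-methylprop-2-enoate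
Product: 15 (5R)-5-[(1S,5R)-5-{1-[(4S)-2,2-dimethyl-1,3-dioxolan-4-yl]ethenyl}-2-methylcyclopent-2-en-1-yl]-3-methylfuran-2(5H)-one
Conditions: second-generation Grubbs catalyst RuCl2(=CHPh)(H2IMes)(PCy3) (5 mol%), toluene, 80 °C
Reagents that add atoms: none
Why: Ring-closing metathesis of the vinyl group with the methacrylate should give the α-methylbutenolide (C7=C11), because the trisubstituted ring alkene and the hindered 1,1-disubstituted C10 alkene are poor partners and closure onto C10 would need a trans-fused bicyclo[3.3.0]octene.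

Step 8
Reactants: 15 (5R)-5-[(1S,5R)-5-{1-[(4S)-2,2-dimethyl-1,3-dioxolan-4-yl]ethenyl}-2-methylcyclopent-2-en-1-yl]-3-methylfuran-2(5H)-one
Product: 16 (5R)-5-{(1S,5R)-5-[(3S)-3,4-dihydroxybut-1-en-2-yl]-2-methylcyclopent-2-en-1-yl}-3-methylfuran-2(5H)-one
Conditions: AcOH/H2O/THF (3:1:1), 40 °C
Reagents that add atoms: none
Why: Acid-catalysed hydrolysis of the isopropylidene acetal, to which the butenolide and the alkenes should be inert.

Step 9
Reactants: 16 (5R)-5-{(1S,5R)-5-[(3S)-3,4-dihydroxybut-1-en-2-yl]-2-methylcyclopent-2-en-1-yl}-3-methylfuran-2(5H)-one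
Product: 17 (5R)-5-{(1S,5R)-5-[(3S)-3-hydroxy-4-iodobut-1-en-2-yl]-2-methylcyclopent-2-en-1-yl}-3-methylfuran-2(5H)-one
Conditions: I2 (1.05 equiv), PPh3, imidazole, CH2Cl2, 0 °C
Reagents that add atoms: iodine, II
Why: Appel-type iodination (Garegg–Samuelsson conditions) should be selective for the primary hydroxyl at 0 °C with one equivalent of reagent, leaving the secondary allylic 9-OH and its configuration untouched.

Step 10
Reactants: 17 (5R)-5-{(1S,5R)-5-[(3S)-3-hydroxy-4-iodobut-1-en-2-yl]-2-methylcyclopent-2-en-1-yl}-3-methylfuran-2(5H)-one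
Product: 18 (1R,5S,6R,7S,9R,11R)-9-hydroxy-10-methylidene-12,6-lactone of the trans-fused hydroazulene (cis-fused α-methyl-γ-lactone O6–C12(=O)–C11(CH3)–C7; C3=C4; 4-methyl)
Conditions: (Me3Si)3SiH (slow addition), AIBN, benzene (0.005 M), 80 °C
Reagents that add atoms: none
Why: Iodine abstraction by (Me3Si)3Si• gives the primary C8 radical, which adds 7-exo-trig to C7, the β-carbon of the α-methylbutenolide, and the C11 α-acyl radical so formed takes hydrogen from the silane, which carries the chain. The closest known reaction type is the Giese-type reductive radical cyclization of alkyl halides onto butenolides and β-alkoxyacrylates, including 7-exo cases. One ring is closed, the seven-membered carbocycle C1–C5–C6–C7–C8–C9–C10, in the 7-exo-trig mode. C7 is controlled by the tether, since the chain hangs from C5 on C6 and can reach C7 only on the lactone face that carries the C5–C6 bond, so the new ring should be cis-fused to the lactone (7S); C11 is controlled by the bicycle, hydrogen being delivered to the convex face anti to the new C7–C8 bond, which leaves the methyl cis to C8 (11R). The step needs 7-exo closure to outrun direct reduction, 1,5-hydrogen transfer from allylic C2–H, 6-exo attack on C3 and the 1,2-vinyl shift of the homoallylic radical; the butenolide is the only electron-poor, polarity-matched alkene for the nucleophilic alkyl radical, and slow addition of the sluggish hydrogen donor at high dilution keeps the silane concentration low.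

Step 11
Reactants: 18 (1R,5S,6R,7S,9R,11R)-9-hydroxy-10-methylidene-12,6-lactone of the trans-fused hydroazulene; 19 2-methylbut-3-yn-2-ol
Product: 21 (1R,5S,6R,7S,9R,11R)-6,9,15-trihydroxy-13-yn-12-one (ring-opened ynone), via dilithiated alkynol 20 (not isolated)
Conditions: 19 (4 equiv), nBuLi (8 equiv), THF, −78 → −20 °C; then 18, −78 °C; aqueous work-up
Reagents that add atoms: none
Why: Addition of the lithium acetylide to the γ-lactone should stop at the tetrahedral mono-adduct, which gives the γ-hydroxy ynone on work-up and frees 6-OH; at −78 °C addition is faster than enolisation, so C11 should keep its configuration.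

Step 12
Reactants: 21 (1R,5S,6R,7S,9R,11R)-6,9,15-trihydroxy-13-yn-12-one
Product: 22 6,9,15-tris(triethylsilyl) ether of ynone 21
Conditions: Et3SiOTf (4 equiv), 2,6-lutidine, CH2Cl2, −78 → 0 °C
Reagents that add atoms: triethylsilyl trifluoromethanesulfonate, CC[Si](CC)(CC)OS(=O)(=O)C(F)(F)F
Why: Silylation with the silyl triflate and 2,6-lutidine should protect the two secondary and the tertiary hydroxyl and drain the ynone from any hemiketal form, so that C12 is the only carbonyl left.

Step 13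
Reactants: 22 6,9,15-tris(triethylsilyl) ether of ynone 21
Product: 23 (12R)-12-hydroxy-13-yne 6,9,15-tris(triethylsilyl) ether (propargylic alcohol)
Conditions: Ru(p-cymene)[(R,R)-TsNCHPhCHPhNH] (2 mol%), iPrOH, rt
Reagents that add atoms: none
Why: Noyori asymmetric transfer hydrogenation of the alkynyl ketone is reagent-controlled (the alkynyl group takes the place of the aryl group of the standard model), so the (R,R)-catalyst should give the (12R)-propargylic alcohol, which is the target configuration (12S once the alkyne is reduced), without reducing the triple bond.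

Step 14
Reactants: 23 (12R)-12-hydroxy-13-yne 6,9,15-tris(triethylsilyl) ether
Product: 24 (12S,13E)-12-hydroxy-13-ene 6,9,15-tris(triethylsilyl) ether (allylic alcohol)
Conditions: NaAlH2(OCH2CH2OMe)2 (Red-Al), THF, 0 °C → rt
Reagents that add atoms: none
Why: Hydroxyl-directed trans-hydroalumination of the propargylic alcohol and protonolysis should give the (E)-allylic alcohol, the isolated alkenes and silyl ethers being inert.

Step 15
Reactants: 24 (12S,13E)-12-hydroxy-13-ene 6,9,15-tris(triethylsilyl) ether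
Product: 25 12-O-acetate of 24
Conditions: Ac2O, pyridine, DMAP (cat.), CH2Cl2, 0 °C → rt
Reagents that add atoms: acetic anhydride, CC(=O)OC(C)=O
Why: DMAP-catalysed acetylation of the only free hydroxyl, 12-OH.

Step 16
Reactants: 25 12-O-acetate of 24
Product: 26 CNP0213969.2, (1R,5S,6R,7S,9R,11R,12S,13E)-12-acetoxy-6,9,15-triol
Conditions: HF·pyridine, pyridine, THF, 0 °C → rt
Reagents that add atoms: none
Why: Fluoride cleavage of the three triethylsilyl ethers with pyridine-buffered HF, conditions under which the allylic acetate should not migrate and the tertiary allylic alcohol should not ionise.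

Compound list
1 | (R)-2,2-dimethyl-1,3-dioxolane-4-carbaldehyde | O=C[C@H]1COC(C)(C)O1 | starting material
2 | (S)-4-ethynyl-2,2-dimethyl-1,3-dioxolane | C#C[C@H]1COC(C)(C)O1 | intermediate
3 | tributyl{1-[(4R)-2,2-dimethyl-1,3-dioxolan-4-yl]ethenyl}stannane | C=C([Sn](CCCC)(CCCC)CCCC)[C@H]1COC(C)(C)O1 | intermediate
4 | cyclopent-2-en-1-one | O=C1C=CCC1 | starting material
5 | prop-2-enal (acrolein) | C=CC=O | starting material
6 | {1-[(4S)-2,2-dimethyl-1,3-dioxolan-4-yl]ethenyl}lithium | [Li]C(=C)[C@H]1COC(C)(C)O1 | intermediate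
7 | {1-[(4R)-2,2-dimethyl-1,3-dioxolan-4-yl]ethenyl}dimethylalane | C=C([Al](C)C)[C@H]1COC(C)(C)O1 | intermediate
8 | dimethylaluminium (3R)-3-{1-[(4S)-2,2-dimethyl-1,3-dioxolan-4-yl]ethenyl}cyclopent-1-en-1-olate | C=C([C@H]2COC(C)(C)O2)[C@@H]1CCC(O[Al](C)C)=C1 | intermediate
9 | (2R,3R)-3-{1-[(4S)-2,2-dimethyl-1,3-dioxolan-4-yl]ethenyl}-2-[(1R)-1-hydroxyprop-2-en-1-yl]cyclopentan-1-one | C=C([C@H]2COC(C)(C)O2)[C@@H]1CCC(=O)[C@H]1[C@@H](C=C)O | intermediate
10 | N'-[(1E,2S,3R)-3-{1-[(4S)-2,2-dimethyl-1,3-dioxolan-4-yl]ethenyl}-2-[(1R)-1-hydroxyprop-2-en-1-yl]cyclopentylidene]-2,4,6-tri(propan-2-yl)benzenesulfonohydrazide | C=C([C@H]2COC(C)(C)O2)[C@@H]1CC/C(=N\NS(=O)(=O)c2c(C(C)C)cc(C(C)C)cc2C(C)C)[C@H]1[C@@H](C=C)O | intermediate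
11 | lithium (1R)-1-[(1S,5R)-5-{1-[(4S)-2,2-dimethyl-1,3-dioxolan-4-yl]ethenyl}-2-lithiocyclopent-2-en-1-yl]prop-2-en-1-olate | C=C([C@H]2COC(C)(C)O2)[C@@H]1CC=C([Li])[C@H]1[C@@H](C=C)O[Li] | intermediate
12 | (1R)-1-[(1S,5R)-5-{1-[(4S)-2,2-dimethyl-1,3-dioxolan-4-yl]ethenyl}-2-methylcyclopent-2-en-1-yl]prop-2-en-1-ol | C=C([C@H]2COC(C)(C)O2)[C@@H]1CC=C(C)[C@H]1[C@@H](C=C)O | intermediate
13 | 2-methylprop-2-enoyl chloride (methacryloyl chloride) | C=C(C)C(=O)Cl | starting material
14 | (1R)-1-[(1S,5R)-5-{1-[(4S)-2,2-dimethyl-1,3-dioxolan-4-yl]ethenyl}-2-methylcyclopent-2-en-1-yl]prop-2-en-1-yl 2-methylprop-2-enoate | C=C([C@H]2COC(C)(C)O2)[C@@H]1CC=C(C)[C@H]1[C@@H](C=C)OC(=O)C(C)=C | intermediate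
15 | (5R)-5-[(1S,5R)-5-{1-[(4S)-2,2-dimethyl-1,3-dioxolan-4-yl]ethenyl}-2-methylcyclopent-2-en-1-yl]-3-methylfuran-2(5H)-one | C=C([C@H]2COC(C)(C)O2)[C@@H]1CC=C(C)[C@H]1[C@@H]1OC(=O)C(C)=C1 | intermediate
16 | (5R)-5-{(1S,5R)-5-[(3S)-3,4-dihydroxybut-1-en-2-yl]-2-methylcyclopent-2-en-1-yl}-3-methylfuran-2(5H)-one | C=C([C@H](O)CO)[C@@H]1CC=C(C)[C@H]1[C@@H]1OC(=O)C(C)=C1 | intermediate
17 | (5R)-5-{(1S,5R)-5-[(3S)-3-hydroxy-4-iodobut-1-en-2-yl]-2-methylcyclopent-2-en-1-yl}-3-methylfuran-2(5H)-one | C=C([C@H](O)CI)[C@@H]1CC=C(C)[C@H]1[C@@H]1OC(=O)C(C)=C1 | intermediate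
18 | (1R,5S,6R,7S,9R,11R)-9-hydroxy-10-methylidene-12,6-lactone of the trans-fused hydroazulene (cis-fused α-methyl-γ-lactone, C3=C4, 4-methyl) | C=C1[C@H](O)C[C@H]3[C@@H](C)C(=O)O[C@H]3[C@@H]2C(C)=CC[C@@H]12 | intermediate
19 | 2-methylbut-3-yn-2-ol | C#CC(C)(C)O | starting material
20 | dilithiated 2-methylbut-3-yn-2-ol (lithium acetylide lithium alkoxide) | [Li]C#CC(C)(C)O[Li] | intermediate
21 | (1R,5S,6R,7S,9R,11R)-6,9,15-trihydroxy-13-yn-12-one (ring-opened ynone) | C=C1[C@H](O)C[C@@H]([C@@H](C)C(=O)C#CC(C)(C)O)[C@@H](O)[C@@H]2C(C)=CC[C@@H]12 | intermediate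
22 | 6,9,15-tris(triethylsilyl) ether of ynone 21 | C=C1[C@H](O[Si](CC)(CC)CC)C[C@@H]([C@@H](C)C(=O)C#CC(C)(C)O[Si](CC)(CC)CC)[C@@H](O[Si](CC)(CC)CC)[C@@H]2C(C)=CC[C@@H]12 | intermediate
23 | (12R)-12-hydroxy-13-yne 6,9,15-tris(triethylsilyl) ether | C=C1[C@H](O[Si](CC)(CC)CC)C[C@@H]([C@@H](C)[C@H](C#CC(C)(C)O[Si](CC)(CC)CC)O)[C@@H](O[Si](CC)(CC)CC)[C@@H]2C(C)=CC[C@@H]12 | intermediate
24 | (12S,13E)-12-hydroxy-13-ene 6,9,15-tris(triethylsilyl) ether | C=C1[C@H](O[Si](CC)(CC)CC)C[C@@H]([C@@H](C)[C@H](/C=C/C(C)(C)O[Si](CC)(CC)CC)O)[C@@H](O[Si](CC)(CC)CC)[C@@H]2C(C)=CC[C@@H]12 | intermediate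
25 | 12-O-acetate of 24 | C=C1[C@H](O[Si](CC)(CC)CC)C[C@@H]([C@@H](C)[C@H](/C=C/C(C)(C)O[Si](CC)(CC)CC)OC(C)=O)[C@@H](O[Si](CC)(CC)CC)[C@@H]2C(C)=CC[C@@H]12 | intermediate
26 | CNP0213969.2, (1R,5S,6R,7S,9R,11R,12S,13E)-12-acetoxy-6,9,15-triol | C=C1[C@H](O)C[C@@H]([C@@H](C)[C@H](/C=C/C(C)(C)O)OC(C)=O)[C@@H](O)[C@@H]2C(C)=CC[C@@H]12 | target

Total step count: 16. Longest linear sequence: 16 steps (1 → 26).

Steps most likely to fail

Step 10 (key step). The C8 radical may be reduced before it cyclizes, or be diverted by hydrogen transfer from allylic C2–H, by 6-exo attack on C3 or by the 1,2-vinyl shift (3-exo closure on C10 and reopening). The fallback closes the same bond by an anionic route. It sets out from iodide 17: silylation (Et3SiOTf, 2,6-lutidine) should give the 9-O-triethylsilyl iodide F1, and Victor Meyer displacement with AgNO2 (Et2O, dark) the primary nitro compound F2. Catalytic tetramethylguanidine (MeCN, 0 °C) should then close C7–C8 by intramolecular nitro-Michael addition to the butenolide, giving the 8-nitro lactone F3 (C8 epimers), again cis-fused and protonated at C11 from the convex face. Radical denitration (Bu3SnH, AIBN, toluene, 110 °C) should give the 9-O-silyl lactone F4, addition of dilithiated alkynol 20 the 9-O-silyl ynone F5, and Et3SiOTf/2,6-lutidine returns the route to 22.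

Step 3. Face selectivity at C1 may be poor (ligand and C9 stereocentre mismatched), methyl may transfer in place of alkenyl, and the trapping with acrolein may show low anti selectivity or conjugate addition. The fallback is a rhodium route through an isolated silyl enol ether. It sets out from stannane 3: tin–lithium exchange (via 6) and ZnCl2 should give the alkenylzinc chloride F6. A [RhCl((R)-binap)]2-catalysed 1,4-addition to 4 in the presence of Me3SiCl (Hayashi–Miyaura type, binap enantiomer chosen for the 3R product) should give the regiodefined trimethylsilyl enol ether F7. MeLi releases the lithium enolate F8, and ZnCl2 followed by acrolein 5 returns the route to aldol 9.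

Step 5. The hydrazone may be deprotonated incompletely or at the wrong site, the alkenyllithium may be protonated by the solvent before methylation (giving the unmethylated alkene), or the alkoxide may be O-methylated. The fallback is an enol triflate cross-coupling. It sets out from aldol 9: Et3SiCl/imidazole should give the silyl ether F9, and KN(SiMe3)2/PhNTf2 at −78 °C the kinetic C3–C4 enol triflate F10. Fe(acac)3-catalysed coupling with MeMgBr should give the methylcyclopentene silyl ether F11, and Bu4NF returns the route to 12.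

Further compounds
F1 | step 10 | 9-O-triethylsilyl ether of iodide 17 | C=C([C@H](O[Si](CC)(CC)CC)CI)[C@@H]1CC=C(C)[C@H]1[C@@H]1OC(=O)C(C)=C1
F2 | step 10 | primary nitro compound (iodine of F1 replaced by NO2) | C=C([C@H](O[Si](CC)(CC)CC)C[N+](=O)[O-])[C@@H]1CC=C(C)[C@H]1[C@@H]1OC(=O)C(C)=C1
F3 | step 10 | 8-nitro-9-O-triethylsilyl tricyclic lactone (C8 epimers) | C=C1[C@H](O[Si](CC)(CC)CC)C([N+](=O)[O-])[C@H]3[C@@H](C)C(=O)O[C@H]3[C@@H]2C(C)=CC[C@@H]12
F4 | step 10 | 9-O-triethylsilyl ether of lactone 18 | C=C1[C@H](O[Si](CC)(CC)CC)C[C@H]3[C@@H](C)C(=O)O[C@H]3[C@@H]2C(C)=CC[C@@H]12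
F5 | step 10 | 9-O-triethylsilyl ether of ynone 21 | C=C1[C@H](O[Si](CC)(CC)CC)C[C@@H]([C@@H](C)C(=O)C#CC(C)(C)O)[C@@H](O)[C@@H]2C(C)=CC[C@@H]12
F6 | step 3 | chloro{1-[(4R)-2,2-dimethyl-1,3-dioxolan-4-yl]ethenyl}zinc | C=C([Zn]Cl)[C@H]1COC(C)(C)O1
F7 | step 3 | {[(3R)-3-{1-[(4S)-2,2-dimethyl-1,3-dioxolan-4-yl]ethenyl}cyclopent-1-en-1-yl]oxy}trimethylsilane | C=C([C@H]2COC(C)(C)O2)[C@@H]1CCC(O[Si](C)(C)C)=C1
F8 | step 3 | lithium (3R)-3-{1-[(4S)-2,2-dimethyl-1,3-dioxolan-4-yl]ethenyl}cyclopent-1-en-1-olate | C=C([C@H]2COC(C)(C)O2)[C@@H]1CCC(O[Li])=C1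
F9 | step 5 | triethylsilyl ether of aldol 9 | C=C([C@H]2COC(C)(C)O2)[C@@H]1CCC(=O)[C@H]1[C@@H](C=C)O[Si](CC)(CC)CC
F10 | step 5 | C3–C4 enol trifluoromethanesulfonate of F9 | C=C([C@H]2COC(C)(C)O2)[C@@H]1CC=C(OS(=O)(=O)C(F)(F)F)[C@H]1[C@@H](C=C)O[Si](CC)(CC)CC
F11 | step 5 | triethylsilyl ether of 12 | C=C([C@H]2COC(C)(C)O2)[C@@H]1CC=C(C)[C@H]1[C@@H](C=C)O[Si](CC)(CC)CC
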